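**Retrosynthetic overview**
- The aryl ether C–O bond is made last, by Mitsunobu coupling of 7-hydroxy-8-methoxycoumarin with a (2R,3R)-epoxy alcohol; the oxirane comes from Sharpless epoxidation of an (E)-allylic alcohol.
- The γ-lactone comes from oxidative lactonisation of a 1,2,4-triol; the (E)-trisubstituted alkene from a (Z)-enol phosphate/Me2CuLi exchange on a β-keto ester, then i-Bu2AlH reduction.
- Key C–C bond (C4'–C5'): vinylogous Mukaiyama aldol of Chan's diene with a C5'–C8' aldehyde, catalysed by Ti(OiPr)4/(R)-1,1'-bi-2-naphthol, which sets C5'.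
- The aldehyde, carrying the quaternary C7' centre, comes from Seebach alkylation of the (S)-lactic acid/pivalaldehyde dioxolanone with allyl bromide, then reduction, acetonide formation and ozonolysis.
- Ring order: coumarin ring in a side branch (Vilsmeier formylation, Wittig–lactonisation), then the γ-lactone ring, then the oxirane ring; the two halves are joined last.

Convention/assumption: side-chain carbons run C1' (ArO–CH2) to C8' (lactone C=O). The target is taken exactly as drawn: (2'R,3'R)-oxirane, C5' S, C7' R (OH trans to the C5' substituent).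

**Route**

Step 1
Reactants: 1 (S)-lactic acid; 2 pivalaldehyde
Product: 3 (2S,5S)-2-tert-butyl-5-methyl-1,3-dioxolan-4-one
Conditions: p-toluenesulfonic acid monohydrate (cat.), H2SO4 (cat.), pentane, reflux, Dean–Stark; recrystallise from Et2O/pentane, −78 °C
Reagents that add atoms: none
Why: Acid-catalysed acetalisation (Seebach dioxolanone formation) leaves the lactic acid centre untouched and gives mainly the cis acetal, upgraded to about 96:4 or better by crystallisation.

Step 2
Reactants: 3 (2S,5S)-2-tert-butyl-5-methyl-1,3-dioxolan-4-one; 4 allyl bromide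
Product: 6 (2S,5R)-2-tert-butyl-5-methyl-5-(prop-2-en-1-yl)-1,3-dioxolan-4-one, via lithium enolate 5 (not isolated)
Conditions: LiN(i-Pr)2, THF, −78 °C; then 4, −78 → −30 °C
Reagents that add atoms: none
Why: Seebach enolate alkylation (self-regeneration of stereocentres): the allyl group enters anti to the tert-butyl group, replacing H with retention and fixing the quaternary centre that becomes C7' (R).

Step 3
Reactants: 6 (2S,5R)-2-tert-butyl-5-methyl-5-(prop-2-en-1-yl)-1,3-dioxolan-4-one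
Product: 7 (2R)-2-methylpent-4-ene-1,2-diol
Conditions: LiAlH4, Et2O, 0 °C → rt; H2O/aq. NaOH work-up
Reagents that add atoms: none
Why: Hydride reduction of the acylal lactone releases the 1,2-diol (the pivalaldehyde unit leaves as neopentyl alcohol) without touching the quaternary centre.

Step 4
Reactants: 7 (2R)-2-methylpent-4-ene-1,2-diol
Product: 8 (4R)-2,2,4-trimethyl-4-(prop-2-en-1-yl)-1,3-dioxolane
Conditions: 2,2-dimethoxypropane, pyridinium p-toluenesulfonate (cat.), CH2Cl2, rt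
Reagents that add atoms: 2,2-dimethoxypropane COC(C)(C)OC
Why: Transacetalisation gives the five-membered acetonide, masking the tertiary and primary hydroxyls (C7'–OH, C8'–OH) through the base, hydride and cuprate steps.

Step 5
Reactants: 8 (4R)-2,2,4-trimethyl-4-(prop-2-en-1-yl)-1,3-dioxolane
Product: 10 2-[(4R)-2,2,4-trimethyl-1,3-dioxolan-4-yl]acetaldehyde, via secondary ozonide 9 (not isolated)
Conditions: O3, CH2Cl2, −78 °C; then PPh3, −78 °C → rt
Reagents that add atoms: ozone [O-][O+]=O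
Why: Ozonolysis with reductive work-up cleaves the terminal alkene to the C5' aldehyde; the acetonide is inert and the quaternary centre cannot epimerise.

Step 6
Reactants: 11 methyl acetoacetate
Product: 12 methyl 3-(trimethylsilyloxy)but-2-enoate (E/Z mixture)
Conditions: Me3SiCl, Et3N, hexane, rt
Reagents that add atoms: chlorotrimethylsilane C[Si](C)(C)Cl
Why: O-silylation of the β-keto ester enol gives the silyl enol ether needed for γ-deprotonation.

Step 7
Reactants: 12 methyl 3-(trimethylsilyloxy)but-2-enoate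
Product: 14 1-methoxy-1,3-bis(trimethylsilyloxy)buta-1,3-diene (Chan's diene), via lithium dienolate 13 (not isolated)
Conditions: LiN(i-Pr)2, THF, −78 °C; then Me3SiCl, −78 → 0 °C; distil
Reagents that add atoms: chlorotrimethylsilane C[Si](C)(C)Cl
Why: Kinetic γ-deprotonation and O-silylation give the acetoacetate dianion equivalent (Chan's diene preparation); no stereocentre is involved.

Step 8
Reactants: 10 2-[(4R)-2,2,4-trimethyl-1,3-dioxolan-4-yl]acetaldehyde; 14 1-methoxy-1,3-bis(trimethylsilyloxy)buta-1,3-diene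
Product: 16 methyl (5S)-5-hydroxy-3-oxo-6-[(4R)-2,2,4-trimethyl-1,3-dioxolan-4-yl]hexanoate, via bis-silyl aldol adduct 15 (not isolated)
Conditions: Ti(OiPr)4 (10 mol %), (R)-1,1'-bi-2-naphthol (10 mol %), 4 Å molecular sieves, THF, −78 °C → rt; then pyridinium p-toluenesulfonate (cat.), MeOH, 0 °C
Reagents that add atoms: none
Why: Catalytic asymmetric vinylogous Mukaiyama aldol: the terminal carbon of the diene adds to the Re face of the aldehyde under control of the (R)-ligand (the sense that gives (R)-carbinols from aryl aldehydes), forming the C4'–C5' bond and setting C5' (5S here), with the remote quaternary centre exerting little bias.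

Step 9
Reactants: 16 methyl (5S)-5-hydroxy-3-oxo-6-[(4R)-2,2,4-trimethyl-1,3-dioxolan-4-yl]hexanoate
Product: 17 methyl (5S)-3-oxo-5-(triethylsilyloxy)-6-[(4R)-2,2,4-trimethyl-1,3-dioxolan-4-yl]hexanoate
Conditions: Et3SiCl, imidazole, CH2Cl2, 0 °C
Reagents that add atoms: chlorotriethylsilane CC[Si](CC)(CC)Cl
Why: Silylation of the secondary alcohol prevents δ-lactonisation and O-phosphorylation in the next step; TES is chosen because mild acid later removes it together with the acetonide.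

Step 10
Reactants: 17 methyl (5S)-3-oxo-5-(triethylsilyloxy)-6-[(4R)-2,2,4-trimethyl-1,3-dioxolan-4-yl]hexanoate
Product: 19 methyl (2Z,5S)-3-[(diethoxyphosphoryl)oxy]-5-(triethylsilyloxy)-6-[(4R)-2,2,4-trimethyl-1,3-dioxolan-4-yl]hex-2-enoate, via sodium enolate 18 (not isolated)
Conditions: NaH, Et2O, 0 °C; then ClP(O)(OEt)2, 0 °C
Reagents that add atoms: diethyl chlorophosphate CCOP(=O)(Cl)OCC
Why: Weiler enol phosphate formation: the sodium-chelated β-keto ester enolate is O-phosphorylated to give the (Z)-enol phosphate, which fixes the alkene geometry.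

Step 11
Reactants: 19 methyl (2Z,5S)-3-[(diethoxyphosphoryl)oxy]-5-(triethylsilyloxy)-6-[(4R)-2,2,4-trimethyl-1,3-dioxolan-4-yl]hex-2-enoate
Product: 20 methyl (2E,5R)-3-methyl-5-(triethylsilyloxy)-6-[(4R)-2,2,4-trimethyl-1,3-dioxolan-4-yl]hex-2-enoate
Conditions: Me2CuLi (from CuI + 2 MeLi), Et2O, −78 → −45 °C
Reagents that add atoms: lithium dimethylcuprate [Li+].C[Cu-]C
Why: Cuprate addition–elimination on the enol phosphate (Weiler coupling) replaces the phosphate by methyl with retention, giving the (E)-trisubstituted enoate; the C5 label changes from S to R only through the priority rules.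

Step 12
Reactants: 20 methyl (2E,5R)-3-methyl-5-(triethylsilyloxy)-6-[(4R)-2,2,4-trimethyl-1,3-dioxolan-4-yl]hex-2-enoate
Product: 21 (2E,5R)-3-methyl-5-(triethylsilyloxy)-6-[(4R)-2,2,4-trimethyl-1,3-dioxolan-4-yl]hex-2-en-1-ol
Conditions: i-Bu2AlH (2.5 equiv), CH2Cl2, −78 °C; aq. potassium sodium tartrate work-up
Reagents that add atoms: none
Why: 1,2-Reduction of the enoate gives the allylic alcohol while C8' is still at the alcohol level, so no lactone competes.

Step 13
Reactants: 21 (2E,5R)-3-methyl-5-(triethylsilyloxy)-6-[(4R)-2,2,4-trimethyl-1,3-dioxolan-4-yl]hex-2-en-1-ol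
Product: 22 tert-butyl({(2E,5R)-3-methyl-5-(triethylsilyloxy)-6-[(4R)-2,2,4-trimethyl-1,3-dioxolan-4-yl]hex-2-en-1-yl}oxy)diphenylsilane
Conditions: t-BuPh2SiCl, imidazole, CH2Cl2, 0 °C → rt
Reagents that add atoms: tert-butyl(chloro)diphenylsilane CC(C)(C)[Si](Cl)(c1ccccc1)c1ccccc1
Why: Silylation with the acid-stable TBDPS group keeps the allylic C1' hydroxyl out of the later oxidation.

Step 14
Reactants: 22 tert-butyl({(2E,5R)-3-methyl-5-(triethylsilyloxy)-6-[(4R)-2,2,4-trimethyl-1,3-dioxolan-4-yl]hex-2-en-1-yl}oxy)diphenylsilane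
Product: 23 (2R,4R,6E)-8-{[tert-butyl(diphenyl)silyl]oxy}-2,6-dimethyloct-6-ene-1,2,4-triol
Conditions: AcOH/THF/H2O (3:1:1), 45 °C
Reagents that add atoms: none
Why: Mild acid hydrolysis removes the acetonide and the TES ether while the primary TBDPS ether survives, exposing the three hydroxyls needed for the lactone.

Step 15
Reactants: 23 (2R,4R,6E)-8-{[tert-butyl(diphenyl)silyl]oxy}-2,6-dimethyloct-6-ene-1,2,4-triol
Product: 25 (3R,5R)-5-[(2E)-4-{[tert-butyl(diphenyl)silyl]oxy}-2-methylbut-2-en-1-yl]-3-hydroxy-3-methyloxolan-2-one, via lactol 24 (not isolated)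
Conditions: 2,2,6,6-tetramethylpiperidin-1-oxyl (TEMPO, 20 mol %), PhI(OAc)2 (2.5 equiv), CH2Cl2, rt
Reagents that add atoms: none
Why: TEMPO-mediated oxidative lactonisation oxidises only the primary alcohol; the aldehyde is trapped by the C5' hydroxyl as a five-membered lactol that is oxidised to the γ-lactone, both stereocentres being untouched.

Step 16
Reactants: 25 (3R,5R)-5-[(2E)-4-{[tert-butyl(diphenyl)silyl]oxy}-2-methylbut-2-en-1-yl]-3-hydroxy-3-methyloxolan-2-one
Product: 26 (3R,5R)-3-hydroxy-5-[(2E)-4-hydroxy-2-methylbut-2-en-1-yl]-3-methyloxolan-2-one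
Conditions: HF·pyridine, pyridine/THF, 0 °C → rt
Reagents that add atoms: none
Why: Buffered fluoride desilylation frees the allylic alcohol without opening the lactone.

Step 17
Reactants: 26 (3R,5R)-3-hydroxy-5-[(2E)-4-hydroxy-2-methylbut-2-en-1-yl]-3-methyloxolan-2-one
Product: 27 (3R,5S)-3-hydroxy-5-{[(2R,3R)-3-(hydroxymethyl)-2-methyloxiran-2-yl]methyl}-3-methyloxolan-2-one
Conditions: Ti(OiPr)4 (30 mol %), D-(−)-diethyl tartrate (36 mol %), t-BuOOH (2 equiv, in decane), 4 Å molecular sieves, CH2Cl2, −25 °C; aq. citric acid work-up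
Reagents that add atoms: tert-butyl hydroperoxide CC(C)(C)OO
Why: Sharpless asymmetric epoxidation: with D-(−)-tartrate an (E)-3-methylalk-2-en-1-ol gives the (2R,3R)-epoxy alcohol (mirror image of the geraniol/L-(+)-tartrate case), setting C2' and C3'; the lactone C5 label becomes S only through the priority rules.

Step 18
Reactants: 28 2-methoxyresorcinol
Product: 30 2,4-dihydroxy-3-methoxybenzaldehyde, via aryl iminium chloride 29 (not isolated)
Conditions: POCl3, HC(O)NMe2 (DMF), MeCN, 0 °C → rt; then H2O, 50 °C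
Reagents that add atoms: N,N-dimethylformamide CN(C)C=O; water O
Why: Vilsmeier–Haack formylation of the symmetric resorcinol can only occur ortho to one hydroxyl and para to the other, so a single aldehyde results.

Step 19
Reactants: 30 2,4-dihydroxy-3-methoxybenzaldehyde
Product: 32 7-hydroxy-8-methoxy-2H-chromen-2-one, via cinnamate ester 31 (not isolated)
Conditions: Ph3P=CHCO2Et (2.2 equiv), N,N-diethylaniline, reflux
Reagents that add atoms: ethyl (triphenylphosphoranylidene)acetate CCOC(=O)C=P(c1ccccc1)(c1ccccc1)c1ccccc1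
Why: Wittig olefination followed by thermal E/Z isomerisation and lactonisation onto the ortho hydroxyl builds the coumarin ring with the 7-OH free and the 8-OMe in place.

Step 20
Reactants: 27 (3R,5S)-3-hydroxy-5-{[(2R,3R)-3-(hydroxymethyl)-2-methyloxiran-2-yl]methyl}-3-methyloxolan-2-one; 32 7-hydroxy-8-methoxy-2H-chromen-2-one
Product: 33 7-{[(2R,3R)-3-{[(2S,4R)-4-hydroxy-4-methyl-5-oxooxolan-2-yl]methyl}-3-methyloxiran-2-yl]methoxy}-8-methoxy-2H-chromen-2-one
Conditions: PPh3, diisopropyl azodicarboxylate, THF, 0 °C → rt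
Reagents that add atoms: none
Why: Mitsunobu etherification: the acidic coumarin phenol displaces the activated primary hydroxyl at the CH2 carbon, so no stereocentre is touched and the tertiary alcohol is inert.

**Compound list**

1 | (S)-lactic acid | C[C@H](O)C(=O)O | starting material
2 | pivalaldehyde | CC(C)(C)C=O | starting material
3 | (2S,5S)-2-tert-butyl-5-methyl-1,3-dioxolan-4-one | C[C@@H]1O[C@H](C(C)(C)C)OC1=O | intermediate
4 | allyl bromide | C=CCBr | starting material
5 | lithium (2S)-2-tert-butyl-5-methyl-2H-1,3-dioxol-4-olate (formed in situ) | CC1=C(O[Li])O[C@@H](C(C)(C)C)O1 | intermediate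
6 | (2S,5R)-2-tert-butyl-5-methyl-5-(prop-2-en-1-yl)-1,3-dioxolan-4-one | C=CC[C@@]1(C)O[C@H](C(C)(C)C)OC1=O | intermediate
7 | (2R)-2-methylpent-4-ene-1,2-diol | C=CC[C@@](C)(O)CO | intermediate
8 | (4R)-2,2,4-trimethyl-4-(prop-2-en-1-yl)-1,3-dioxolane | C=CC[C@]1(C)COC(C)(C)O1 | intermediate
9 | 3-{[(4R)-2,2,4-trimethyl-1,3-dioxolan-4-yl]methyl}-1,2,4-trioxolane (both epimers at the trioxolane carbon; formed in situ) | C1(C[C@]2(C)COC(C)(C)O2)OCOO1 | intermediate
10 | 2-[(4R)-2,2,4-trimethyl-1,3-dioxolan-4-yl]acetaldehyde | O=CC[C@]1(C)COC(C)(C)O1 | intermediate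
11 | methyl acetoacetate | COC(=O)CC(C)=O | starting material
12 | methyl 3-(trimethylsilyloxy)but-2-enoate (E/Z mixture) | COC(=O)C=C(C)O[Si](C)(C)C | intermediate
13 | lithium 1-methoxy-3-(trimethylsilyloxy)buta-1,3-dien-1-olate (formed in situ) | C=C(O[Si](C)(C)C)C=C(OC)O[Li] | intermediate
14 | 1-methoxy-1,3-bis(trimethylsilyloxy)buta-1,3-diene (ketene acetal geometry not controlled) | C=C(O[Si](C)(C)C)C=C(OC)O[Si](C)(C)C | intermediate
15 | methyl (5S)-3,5-bis(trimethylsilyloxy)-6-[(4R)-2,2,4-trimethyl-1,3-dioxolan-4-yl]hex-2-enoate (formed in situ) | COC(=O)C=C(O[Si](C)(C)C)C[C@@H](O[Si](C)(C)C)C[C@]1(C)COC(C)(C)O1 | intermediate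
16 | methyl (5S)-5-hydroxy-3-oxo-6-[(4R)-2,2,4-trimethyl-1,3-dioxolan-4-yl]hexanoate | COC(=O)CC(=O)C[C@@H](O)C[C@]1(C)COC(C)(C)O1 | intermediate
17 | methyl (5S)-3-oxo-5-(triethylsilyloxy)-6-[(4R)-2,2,4-trimethyl-1,3-dioxolan-4-yl]hexanoate | COC(=O)CC(=O)C[C@@H](O[Si](CC)(CC)CC)C[C@]1(C)COC(C)(C)O1 | intermediate
18 | sodium (2Z,5S)-1-methoxy-1-oxo-5-(triethylsilyloxy)-6-[(4R)-2,2,4-trimethyl-1,3-dioxolan-4-yl]hex-2-en-3-olate (formed in situ) | COC(=O)/C=C(/C[C@@H](O[Si](CC)(CC)CC)C[C@]1(C)COC(C)(C)O1)O[Na] | intermediate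
19 | methyl (2Z,5S)-3-[(diethoxyphosphoryl)oxy]-5-(triethylsilyloxy)-6-[(4R)-2,2,4-trimethyl-1,3-dioxolan-4-yl]hex-2-enoate | COC(=O)/C=C(/C[C@@H](O[Si](CC)(CC)CC)C[C@]1(C)COC(C)(C)O1)OP(=O)(OCC)OCC | intermediate
20 | methyl (2E,5R)-3-methyl-5-(triethylsilyloxy)-6-[(4R)-2,2,4-trimethyl-1,3-dioxolan-4-yl]hex-2-enoate | COC(=O)/C=C(\C)C[C@@H](O[Si](CC)(CC)CC)C[C@]1(C)COC(C)(C)O1 | intermediate
21 | (2E,5R)-3-methyl-5-(triethylsilyloxy)-6-[(4R)-2,2,4-trimethyl-1,3-dioxolan-4-yl]hex-2-en-1-ol | OC/C=C(\C)C[C@@H](O[Si](CC)(CC)CC)C[C@]1(C)COC(C)(C)O1 | intermediate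
22 | tert-butyl({(2E,5R)-3-methyl-5-(triethylsilyloxy)-6-[(4R)-2,2,4-trimethyl-1,3-dioxolan-4-yl]hex-2-en-1-yl}oxy)diphenylsilane | CC(C)(C)[Si](c1ccccc1)(c1ccccc1)OC/C=C(\C)C[C@@H](O[Si](CC)(CC)CC)C[C@]2(C)COC(C)(C)O2 | intermediate
23 | (2R,4R,6E)-8-{[tert-butyl(diphenyl)silyl]oxy}-2,6-dimethyloct-6-ene-1,2,4-triol | CC(C)(C)[Si](c1ccccc1)(c1ccccc1)OC/C=C(\C)C[C@@H](O)C[C@@](C)(O)CO | intermediate
24 | (3R,5R)-5-[(2E)-4-{[tert-butyl(diphenyl)silyl]oxy}-2-methylbut-2-en-1-yl]-3-methyloxolane-2,3-diol (both anomers; formed in situ) | CC(C)(C)[Si](c1ccccc1)(c1ccccc1)OC/C=C(\C)C[C@@H]2C[C@@](C)(O)C(O)O2 | intermediate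
25 | (3R,5R)-5-[(2E)-4-{[tert-butyl(diphenyl)silyl]oxy}-2-methylbut-2-en-1-yl]-3-hydroxy-3-methyloxolan-2-one | CC(C)(C)[Si](c1ccccc1)(c1ccccc1)OC/C=C(\C)C[C@@H]2C[C@@](C)(O)C(=O)O2 | intermediate
26 | (3R,5R)-3-hydroxy-5-[(2E)-4-hydroxy-2-methylbut-2-en-1-yl]-3-methyloxolan-2-one | OC/C=C(\C)C[C@@H]1C[C@@](C)(O)C(=O)O1 | intermediate
27 | (3R,5S)-3-hydroxy-5-{[(2R,3R)-3-(hydroxymethyl)-2-methyloxiran-2-yl]methyl}-3-methyloxolan-2-one | OC[C@H]1O[C@]1(C)C[C@@H]2C[C@@](C)(O)C(=O)O2 | intermediate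
28 | 2-methoxyresorcinol (2-methoxybenzene-1,3-diol) | COc1c(O)cccc1O | starting material
29 | [(2,4-dihydroxy-3-methoxyphenyl)methylidene]dimethylammonium chloride (formed in situ) | C[N+](C)=Cc1ccc(O)c(OC)c1O.[Cl-] | intermediate
30 | 2,4-dihydroxy-3-methoxybenzaldehyde | COc1c(O)ccc(C=O)c1O | intermediate
31 | ethyl (2E)-3-(2,4-dihydroxy-3-methoxyphenyl)prop-2-enoate (formed in situ) | CCOC(=O)/C=C/c1ccc(O)c(OC)c1O | intermediate
32 | 7-hydroxy-8-methoxy-2H-chromen-2-one | COc1c(O)ccc2ccc(=O)oc12 | intermediate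
33 | 7-{[(2R,3R)-3-{[(2S,4R)-4-hydroxy-4-methyl-5-oxooxolan-2-yl]methyl}-3-methyloxiran-2-yl]methoxy}-8-methoxy-2H-chromen-2-one | COc1c(OC[C@H]2O[C@]2(C)C[C@@H]2C[C@@](C)(O)C(=O)O2)ccc2ccc(=O)oc12 | target

**Step count and risks**

Total steps: 20. Longest linear sequence: 16 (steps 1–5, 8–17, 20).

Three steps most likely to fail:

1. Step 8. Face selectivity and turnover of the titanium/binaphthol catalyst on an unactivated aliphatic aldehyde with a Lewis-basic acetonide are the least certain point. The fallback sets out from 10 and replaces catalyst control by reagent control. Brown allylation with (+)-B-allyldiisopinocampheylborane (Et2O, −78 °C; NaOH/H2O2 work-up), which attacks the Re face, gives (2R)-1-[(4R)-2,2,4-trimethyl-1,3-dioxolan-4-yl]pent-4-en-2-ol F1. Silylation (Et3SiCl, imidazole) gives triethyl({(2R)-1-[(4R)-2,2,4-trimethyl-1,3-dioxolan-4-yl]pent-4-en-2-yl}oxy)silane F2. Ozonolysis (O3; PPh3) gives (3S)-3-(triethylsilyloxy)-4-[(4R)-2,2,4-trimethyl-1,3-dioxolan-4-yl]butanal F3. Roskamp homologation with methyl diazoacetate and SnCl2 (cat.) in CH2Cl2 then gives the β-keto ester, and the route is rejoined at 17.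

2. Step 15. The tertiary/primary 1,2-diol could suffer glycol cleavage by PhI(OAc)2, or the α-hydroxy aldehyde could over-oxidise before the lactol closes. The fallback sets out from 23 and goes through the acid instead of the lactol. Oxidation of the primary alcohol with TEMPO (cat.)/NaClO2/NaOCl (cat.) in MeCN–phosphate buffer (pH 6.7, 35 °C) gives (2R,4R,6E)-8-{[tert-butyl(diphenyl)silyl]oxy}-2,4-dihydroxy-2,6-dimethyloct-6-enoic acid F4. Lactonisation with pyridinium p-toluenesulfonate (cat.) in CH2Cl2 then closes the ring, and the route is rejoined at 25.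

3. Step 17. The free α-hydroxy lactone may bind the titanium–tartrate catalyst and slow or derail the epoxidation. The fallback sets out from 26 and inverts the order of the last two operations. Mitsunobu coupling of 26 with 32 (PPh3, diisopropyl azodicarboxylate, THF) gives 7-({(2E)-4-[(2R,4R)-4-hydroxy-4-methyl-5-oxooxolan-2-yl]-3-methylbut-2-en-1-yl}oxy)-8-methoxy-2H-chromen-2-one F5. Shi epoxidation with the D-fructose-derived ketone 1,2:4,5-di-O-isopropylidene-β-D-erythro-2,3-hexodiulo-2,6-pyranose (30 mol %), KHSO5, K2CO3, MeCN/dimethoxymethane/aqueous buffer, 0 °C, short reaction time, delivers the (R,R)-oxirane on the electron-rich trisubstituted alkene. The route is rejoined at 33.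

**Further compounds**

F1 | step 8 | (2R)-1-[(4R)-2,2,4-trimethyl-1,3-dioxolan-4-yl]pent-4-en-2-ol | C=CC[C@@H](O)C[C@]1(C)COC(C)(C)O1
F2 | step 8 | triethyl({(2R)-1-[(4R)-2,2,4-trimethyl-1,3-dioxolan-4-yl]pent-4-en-2-yl}oxy)silane | C=CC[C@@H](O[Si](CC)(CC)CC)C[C@]1(C)COC(C)(C)O1
F3 | step 8 | (3S)-3-(triethylsilyloxy)-4-[(4R)-2,2,4-trimethyl-1,3-dioxolan-4-yl]butanal | O=CC[C@@H](O[Si](CC)(CC)CC)C[C@]1(C)COC(C)(C)O1
F4 | step 15 | (2R,4R,6E)-8-{[tert-butyl(diphenyl)silyl]oxy}-2,4-dihydroxy-2,6-dimethyloct-6-enoic acid | CC(C)(C)[Si](c1ccccc1)(c1ccccc1)OC/C=C(\C)C[C@@H](O)C[C@@](C)(O)C(=O)O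
F5 | step 17 | 7-({(2E)-4-[(2R,4R)-4-hydroxy-4-methyl-5-oxooxolan-2-yl]-3-methylbut-2-en-1-yl}oxy)-8-methoxy-2H-chromen-2-one | COc1c(OC/C=C(\C)C[C@@H]2C[C@@](C)(O)C(=O)O2)ccc2ccc(=O)oc12
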